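Compound numbers are those of the steps and of the compound list below.

## Analysis of the target

The target 16 is a flavone: a 4H-chromen-4-one (benzo ring A fused to pyranone ring C) with an aryl ring B on C2. Ring A is fully substituted, with hydroxyls on C5 and C7, methoxyls on C6 and C8, the carbonyl-bearing C4a and the oxygen-bearing C8a. Ring B carries a methoxyl on C2' and hydroxyls on C3' and C6', so C1' lies between two oxygenated carbons and the C2–C1' bond is crowded. There is no stereocentre; the C2–C1' axis has only O1 and the C3 hydrogen on the chromone side, so lasting atropisomers are not expected. The sensitive parts are three: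
- the hydroquinone of ring B (C3' and C6' hydroxyls para to each other), which air oxidises to the quinone in base;
- the pyranone, which strong base opens at C2;
- the C6' hydroxyl, which in any open-chain 1,3-dicarbonyl form could close onto C4 and give an isomeric flavone.

The difficulty is therefore not the skeleton but seven oxygens of two kinds (four OH, three OMe) on two crowded rings, and the attachment of ring C to a hexasubstituted ring A. The strategy rests on one feature: without O1, ring A is a 1,2,3,4-tetraoxygenated benzene with a single ring C–H, at C8a. That carbon is ortho to C4a, ortho to the C8 methoxyl and para to the C6 methoxyl, the position at which an arene radical cation accepts a nucleophile.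

## Retrosynthetic reasoning

**From 16 back to 15.** The last bonds cut are the two benzyl–oxygen bonds at the C5 and C7 oxygens. Hydrogenolysis is neutral and reducing, so the chelated C5 hydroxyl and the air-sensitive hydroquinone appear together only in the final flask. Benzyl, not acyl, is chosen for ring A because ring A must remain the most electron-rich arene of the key-step substrate.

**From 15 back to 14.** The two acetyl–oxygen bonds on ring B are cut. The acetates lower the electron density of ring B so that the anode should leave it alone. The one on the C6' oxygen also keeps that oxygen from closing onto C4 while the molecule is still an open diketone. The forward step is a mild methanolysis that must not open the pyranone.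

**From 14 back to 13 (key disconnection).** The O1–C8a bond is cut, which opens ring C to the 1,3-diketone 13 and leaves a hydrogen on C8a. This bond is chosen over C2=C3 or C2–C1' because only its cleavage lowers the oxygen count of ring A from five to four while leaving the two aromatic halves joined by an ordinary diketone. The gain is a ring A without any leaving group: C8a is its only C–H, so the site of closure is fixed by the substitution pattern. The forward reaction must remove two electrons and two protons, join the oxygen on C2 to C8a, and spare ring B, the benzyl groups and the product.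

**From 13 back to 5 and 12.** The C2–C3 bond of the diketone is cut, between the acyl carbon of 12 and the methyl carbon of 5. This splits the molecule into its two aromatic halves, and the crowded C2–C1' bond never has to be formed because it is the aryl–carbonyl bond of 12. The forward reaction is a C-acylation of a methyl ketone that must tolerate two aryl acetates. That rules out strong amide bases and points to soft enolisation with a magnesium salt and a tertiary amine.

**From 5 back to 1 via 4, 3 and 2.** The benzyl ethers are cut, and the C–O bond at the future C5 is traced back to a C–Br bond in 3 and to a C–H bond in 2. Acetosyringone 1 already holds the acetyl carbon and the methoxyl–hydroxyl–methoxyl triad that becomes C6, C7 and C8. Its two free ring positions are equivalent, so substituting one gives the tetraoxygenated pattern and leaves the other as the C8a hydrogen. The forward steps must brominate the ring and not the methyl group, and must turn a hindered aryl bromide into a phenol.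

**From 12 back to 6 via 11, 10, 9, 8 and 7.** The acid chloride goes back to acid 11, the acetates to the dihydroxy acid 10, and this to the bis-acetal 9. The aryl–carboxyl bond of 9 is cut at the carbon between the methoxyl and an acetal oxygen, which leads through aryllithium 8 to 7 and to 2-methoxyhydroquinone 6. A directed metalation reaches that position first because two oxygen groups flank it. The later exchange of acetal for acetate is the price of needing a directing group in one step and an electron-withdrawing group in the key step.

## Alternatives that were turned down

**Alternative 1:** Ring A is made, not bought: the C4a–C8a and O1–C2 bonds are cut together, which unrolls ring A into a polyketide-like chain stored as the 2-pyranone A1. A1 is a 4-hydroxy-3,5-dimethoxy-2-pyranone whose C6 side chain is a methylene, a ketone and an alkyne ending in the protected ring B.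
- Forward key step: Mg(OMe)2 in methanol would open the lactone to a methyl triketo ester. The methylene between the C4 and C5 carbonyls would attack the ester carbon in a Claisen condensation to give an acylphloroglucinol, and an ortho phenoxide would add to the ynone (6-endo-dig) to give flavone A2.
- For it: two rings form in one flask, the C5 and C7 hydroxyls emerge free, and the new ring A is symmetric, so either ortho oxygen gives the same flavone. Only the two acetal groups on ring B remain to be removed, so its end game is shorter than the chosen one, which needs two deprotections.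
- Against it: A1 combines a doubly α-methoxylated pyranone with an aryl ynone and would itself need a long sequence with several uncertain steps. Methoxide adds readily to ynones, so conjugate addition of the solvent competes with lactone opening. The open chain can also cyclise by aldol condensation instead of Claisen condensation.
- Comparison: the chosen strategy takes ring A ready-made from 1 and puts its risk into one step on a robust substrate; this alternative spreads risk over precursor synthesis and cascade alike.

**Alternative 2:** The C2=C3 bond is cut. The precursor A3 is an ortho-acyloxyphenacyl ylide: the oxygen on C8a is esterified by the ring B acid and the acetyl carbon carries a triphenylphosphoranylidene group.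
- Forward key step: on heating in toluene the ylide carbon (C3) would add to the ester carbonyl (C2), and loss of the phosphine oxide would give the perbenzylated flavone A4 (intramolecular ester Wittig reaction).
- For it: this closure is established for flavones and runs under neutral conditions, so its key step is more certain than the anodic closure. One hydrogenolysis of four benzyl ethers would finish the synthesis. On both counts it is stronger.
- Against it: O1 must be on ring A from the outset, so the starting ring is a hexasubstituted acetophenone with five oxygens in three states (one free, two benzylated, two methylated), far longer to make than 5. The ester that must accept the ylide is a 2,6-disubstituted benzoate, a poor and hindered electrophile. The same hindrance burdens the esterification of a phenol flanked by an acyl group and a methoxyl.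
- Comparison: in the chosen route C8a enters as a C–H, so ring A needs only four oxygens and comes from 1 in four steps. The hindered ring B carbonyl reacts as an acid chloride with a small enolate, not as an ester with a bulky ylide.

**Alternative 3:** The crowded C2–C1' bond is cut, with a temporary lactone from the C6' oxygen to a carboxyl on C3 as the tether. The precursor A5 is the 2-bromoaryl ester of a chromone-3-carboxylic acid.
- Forward key step: with Pd(OAc)2, PCy3, K2CO3 and pivalic acid, zerovalent palladium would insert into the C1'–Br bond. The C2–H of the chromone would be cleaved by concerted metalation–deprotonation, and reductive elimination would give the lactone-bridged flavone A6.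
- For it: the most hindered bond of the target is made intramolecularly, and the tether protects the C6' hydroxyl on the way. Intramolecular direct arylation is a known reaction type, so here too the key step stands on firmer ground than the chosen one.
- Against it: ring A again needs O1 in place and also a carboxyl on C3. An aryl ester of an electron-poor acid must survive carbonate at high temperature. Oxidative addition at an electron-rich, doubly ortho-substituted bromide is slow. After the key step the lactone must be opened and C3 decarboxylated under conditions in which hydroxide can also open the pyranone and let the freed C6' oxygen close onto C4, before two kinds of protecting group are removed.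
- Comparison: the chosen route never has to make the C2–C1' bond, because it is the aryl–carbonyl bond of 12 from the start. It needs two steps after its key step where this alternative needs at least four.

Key step: step 11

Remark on the chemistry: rotation about the C2–C1' bond is assumed to be free at room temperature, so no stereochemical element needs control; acid chloride 12 is assumed to be used as obtained after evaporation.

## Route

Step 1
Reactants: 1 acetosyringone (1-(4-hydroxy-3,5-dimethoxyphenyl)ethanone)
Product: 2 1-[4-(benzyloxy)-3,5-dimethoxyphenyl]ethanone
Conditions: BnBr, K2CO3, DMF, rt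
Reagents that add atoms: benzyl bromide, BrCc1ccccc1
Why: Williamson ether synthesis; the phenol, acidified by the para acetyl group, is alkylated under carbonate, and capping it first keeps the brominating agent of step 2 from oxidising a free 2,6-dimethoxyphenol.

Step 2
Reactants: 2 1-[4-(benzyloxy)-3,5-dimethoxyphenyl]ethanone
Product: 3 1-[4-(benzyloxy)-2-bromo-3,5-dimethoxyphenyl]ethanone
Conditions: NBS, MeCN, 0 °C → rt, dark
Reagents that add atoms: N-bromosuccinimide, O=C1CCC(=O)N1Br
Why: Electrophilic aromatic bromination; C2 and C6 are equivalent and each is ortho to one methoxyl and para to the other, so one monobromide should form, and neutral NBS in a polar solvent without light disfavours enol (side-chain) and radical (benzylic) bromination.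

Step 3
Reactants: 3 1-[4-(benzyloxy)-2-bromo-3,5-dimethoxyphenyl]ethanone
Product: 4 1-[4-(benzyloxy)-2-hydroxy-3,5-dimethoxyphenyl]ethanone
Conditions: Pd2(dba)3 (cat.), tBuXPhos (cat.), KOH, 1,4-dioxane/H2O, 100 °C; then aq. HCl
Reagents that add atoms: potassium hydroxide, [K+].[OH-]
Why: Palladium-catalysed hydroxylation of an aryl bromide (C–O cross-coupling with hydroxide); the bulky biaryl phosphine permits reductive elimination of the aryl–oxygen bond at the hindered carbon, and the product is held as its phenoxide, which does not couple further.

Step 4
Reactants: 4 1-[4-(benzyloxy)-2-hydroxy-3,5-dimethoxyphenyl]ethanone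
Product: 5 1-[2,4-bis(benzyloxy)-3,5-dimethoxyphenyl]ethanone
Conditions: BnBr, K2CO3, Bu4NI (cat.), DMF, 60 °C
Reagents that add atoms: benzyl bromide, BrCc1ccccc1
Why: Williamson ether synthesis; the chelated ortho-hydroxy ketone needs gentle heating, and carbonate is too weak a base to alkylate the methyl ketone.

Step 5
Reactants: 6 2-methoxyhydroquinone (2-methoxybenzene-1,4-diol)
Product: 7 2-methoxy-1,4-bis(methoxymethoxy)benzene
Conditions: MOMCl, i-Pr2NEt, CH2Cl2, 0 °C → rt, N2
Reagents that add atoms: chloromethyl methyl ether, COCCl
Why: O-alkylation of both phenols by the chloromethyl ether under amine base (acetal protection); the methoxymethyl ethers serve as directing groups for step 6, and the inert atmosphere keeps the hydroquinone from oxidising.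

Step 6
Reactants: 7 2-methoxy-1,4-bis(methoxymethoxy)benzene
Product: 9 2-methoxy-3,6-bis(methoxymethoxy)benzoic acid, via aryllithium 8 (not isolated)
Conditions: n-BuLi, TMEDA, THF, −78 → 0 °C; CO2, −78 °C → rt; cold 1 M HCl to pH 3
Reagents that add atoms: carbon dioxide, O=C=O; n-butyllithium, [Li]CCCC (supplies the lithium of 8 only)
Why: Directed ortho-metalation followed by carboxylation; C3 lies between the methoxyl and a methoxymethoxy group, so both oxygens coordinate lithium and acidify this hydrogen, as in the lithiation of 1,2,4-trialkoxybenzenes, and CO2 traps 8 as the carboxylate.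

Step 7
Reactants: 9 2-methoxy-3,6-bis(methoxymethoxy)benzoic acid
Product: 10 3,6-dihydroxy-2-methoxybenzoic acid
Conditions: 2 M HCl, THF/H2O, rt, N2
Reagents that add atoms: none
Why: Acid hydrolysis of the two acetals; the 2,6-disubstituted acid should neither esterify nor decarboxylate under these mild conditions, and oxygen is excluded to protect the hydroquinone.

Step 8
Reactants: 10 3,6-dihydroxy-2-methoxybenzoic acid
Product: 11 3,6-diacetoxy-2-methoxybenzoic acid
Conditions: Ac2O, pyridine, DMAP (cat.), 0 °C → rt; H2O, then 1 M HCl
Reagents that add atoms: acetic anhydride, CC(=O)OC(C)=O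
Why: Acetylation of both phenols by nucleophilic catalysis; any mixed anhydride at the carboxyl group is hydrolysed in the aqueous work-up, as in the preparation of O-acetylsalicylic acids.

Step 9
Reactants: 11 3,6-diacetoxy-2-methoxybenzoic acid
Product: 12 3,6-diacetoxy-2-methoxybenzoyl chloride
Conditions: (COCl)2, DMF (cat.), CH2Cl2, 0 °C → rt; evaporate
Reagents that add atoms: oxalyl chloride, O=C(Cl)C(Cl)=O
Why: Acid chloride formation through the chloroiminium (Vilsmeier-type) catalyst; the neutral, gas-evolving conditions leave the aryl acetates untouched.

Step 10
Reactants: 5 1-[2,4-bis(benzyloxy)-3,5-dimethoxyphenyl]ethanone; 12 3,6-diacetoxy-2-methoxybenzoyl chloride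
Product: 13 1-[2,4-bis(benzyloxy)-3,5-dimethoxyphenyl]-3-(3,6-diacetoxy-2-methoxyphenyl)propane-1,3-dione
Conditions: MgBr2·OEt2, i-Pr2NEt, CH2Cl2, 0 °C → rt; cold 1 M HCl
Reagents that add atoms: none
Why: Soft-enolisation crossed Claisen condensation (C-acylation of a ketone by an acid chloride); magnesium coordination acidifies the methyl ketone enough for the tertiary amine to enolise it, the magnesium enolate is acylated on carbon, and the product is held as a magnesium diketonate chelate that resists further acylation, while the mild base should spare the aryl acetates.

Step 11
Reactants: 13 1-[2,4-bis(benzyloxy)-3,5-dimethoxyphenyl]-3-(3,6-diacetoxy-2-methoxyphenyl)propane-1,3-dione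
Product: 14 2-(3,6-diacetoxy-2-methoxyphenyl)-5,7-bis(benzyloxy)-6,8-dimethoxy-4H-chromen-4-one
Conditions: graphite anode, Pt cathode, undivided cell, Bu4NBF4 (0.1 M), (CF3)2CHOH, constant current (ca. 3 mA cm−2, ca. 2.2 F mol−1), rt
Reagents that add atoms: none
Why: Proposed new method: the anode should remove one electron from ring A, the only arene of 13 with four alkoxy donors, to give a radical cation with much of its positive charge at C8a, the lone ring C–H, which is ortho to the C8 methoxyl and para to the C6 methoxyl; the oxygen on C2 of the enolised diketone, brought over C8a by rotation about the C3–C4 bond, adds there, and loss of a proton, a second electron and the C8a proton restores the arene as the chromen-4-one while protons are reduced to H2 at the cathode. The closest known reaction types are anodic dehydrogenative C–O cyclisations of electron-rich arenes (biaryl-2-carboxylic acids to benzocoumarins) and the copper-catalysed O-arylation of 2-haloaryl 1,3-diketones to flavones, which forms the same O1–C8a bond from a C–Br bond. Ring C closes in a six-membered mode, formally a 6-endo-trig attack of oxygen on the ring carbon with the C4a–C8a bond inside the new ring, and no stereocentre is formed. The step needs chemoselective oxidation of ring A, which the two acetoxy groups on ring B and the unactivated phenyl rings of the benzyl ethers should secure, and site selectivity, which is fixed because C8a is the only hydrogen-bearing carbon of ring A and closure through the other diketone oxygen would be four-membered. Attack at the benzyloxy-bearing C5 cannot rearomatise and should revert in the non-nucleophilic solvent. Hexafluoroisopropanol stabilises the radical cation without trapping it and hydrogen-bonds to the product carbonyl, which together with control of the charge passed should limit over-oxidation of 14.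

Step 12
Reactants: 14 2-(3,6-diacetoxy-2-methoxyphenyl)-5,7-bis(benzyloxy)-6,8-dimethoxy-4H-chromen-4-one
Product: 15 5,7-bis(benzyloxy)-2-(3,6-dihydroxy-2-methoxyphenyl)-6,8-dimethoxy-4H-chromen-4-one
Conditions: K2CO3 (cat.), degassed MeOH/THF, 0 °C → rt, Ar; then aq. NH4Cl
Reagents that add atoms: none
Why: Base-catalysed transesterification of aryl acetates; phenoxide is a good leaving group, so methanolysis should be fast well below the temperature at which methoxide opens the pyranone, and exclusion of oxygen keeps the new hydroquinone from oxidising.

Step 13
Reactants: 15 5,7-bis(benzyloxy)-2-(3,6-dihydroxy-2-methoxyphenyl)-6,8-dimethoxy-4H-chromen-4-one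
Product: 16 5,7,3',6'-tetrahydroxy-6,8,2'-trimethoxyflavone (2-(3,6-dihydroxy-2-methoxyphenyl)-5,7-dihydroxy-6,8-dimethoxy-4H-chromen-4-one)
Conditions: H2 (1 atm), Pd/C, EtOAc/MeOH, rt; filter under Ar
Reagents that add atoms: none
Why: Catalytic hydrogenolysis of aryl benzyl ethers; the benzylic C–O bonds should cleave under one atmosphere of hydrogen faster than the conjugated C2=C3 bond of a flavone is reduced, and the neutral reducing medium delivers the hydroquinone without exposure to base.

## Compound list

1 | acetosyringone, 1-(4-hydroxy-3,5-dimethoxyphenyl)ethanone | CC(=O)c1cc(OC)c(O)c(OC)c1 | starting material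
2 | 1-[4-(benzyloxy)-3,5-dimethoxyphenyl]ethanone | CC(=O)c1cc(OC)c(OCc2ccccc2)c(OC)c1 | intermediate
3 | 1-[4-(benzyloxy)-2-bromo-3,5-dimethoxyphenyl]ethanone | CC(=O)c1cc(OC)c(OCc2ccccc2)c(OC)c1Br | intermediate
4 | 1-[4-(benzyloxy)-2-hydroxy-3,5-dimethoxyphenyl]ethanone | CC(=O)c1cc(OC)c(OCc2ccccc2)c(OC)c1O | intermediate
5 | 1-[2,4-bis(benzyloxy)-3,5-dimethoxyphenyl]ethanone | CC(=O)c1cc(OC)c(OCc2ccccc2)c(OC)c1OCc1ccccc1 | intermediate
6 | 2-methoxyhydroquinone, 2-methoxybenzene-1,4-diol | COc1cc(O)ccc1O | starting material
7 | 2-methoxy-1,4-bis(methoxymethoxy)benzene | COCOc1ccc(OCOC)c(OC)c1 | intermediate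
8 | 2-methoxy-3,6-bis(methoxymethoxy)phenyllithium | [Li]c1c(OC)c(OCOC)ccc1OCOC | intermediate (not isolated)
9 | 2-methoxy-3,6-bis(methoxymethoxy)benzoic acid | COCOc1ccc(OCOC)c(OC)c1C(=O)O | intermediate
10 | 3,6-dihydroxy-2-methoxybenzoic acid | COc1c(O)ccc(O)c1C(=O)O | intermediate
11 | 3,6-diacetoxy-2-methoxybenzoic acid | COc1c(OC(C)=O)ccc(OC(C)=O)c1C(=O)O | intermediate
12 | 3,6-diacetoxy-2-methoxybenzoyl chloride | COc1c(OC(C)=O)ccc(OC(C)=O)c1C(Cl)=O | intermediate
13 | 1-[2,4-bis(benzyloxy)-3,5-dimethoxyphenyl]-3-(3,6-diacetoxy-2-methoxyphenyl)propane-1,3-dione | COc1cc(C(=O)CC(=O)c2c(OC)c(OC(C)=O)ccc2OC(C)=O)c(OCc2ccccc2)c(OC)c1OCc1ccccc1 | intermediate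
14 | 2-(3,6-diacetoxy-2-methoxyphenyl)-5,7-bis(benzyloxy)-6,8-dimethoxy-4H-chromen-4-one | COc1c(OC(C)=O)ccc(OC(C)=O)c1-c1cc(=O)c2c(OCc3ccccc3)c(OC)c(OCc3ccccc3)c(OC)c2o1 | intermediate
15 | 5,7-bis(benzyloxy)-2-(3,6-dihydroxy-2-methoxyphenyl)-6,8-dimethoxy-4H-chromen-4-one | COc1c(O)ccc(O)c1-c1cc(=O)c2c(OCc3ccccc3)c(OC)c(OCc3ccccc3)c(OC)c2o1 | intermediate
16 | 5,7,3',6'-tetrahydroxy-6,8,2'-trimethoxyflavone | COc1c(O)ccc(O)c1-c1cc(=O)c2c(O)c(OC)c(O)c(OC)c2o1 | target

## Step count and least certain steps

Total step count: 13. Longest linear sequence: 9 steps (steps 5 to 13, from 6 to 16). The ring A branch (steps 1 to 4) joins at step 10.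

**Step 11 (key step, the one proposed as a new method).** The electron removed from 13 may not lead to closure. The likely failures are:
- loss of a benzyl cation from the ring A radical cation;
- oxidation at the enol;
- further oxidation of the flavone once formed, since its ring A is not much harder to oxidise than that of 13.

The fallback makes the same O1–C8a bond by known chemistry from a C–Br bond. It sets out from 5, which NBS in MeCN should brominate at its only free ring position to give 1-[2,4-bis(benzyloxy)-6-bromo-3,5-dimethoxyphenyl]ethanone F1. C-acylation of F1 with 12 under the conditions of step 10 gives 1-[2,4-bis(benzyloxy)-6-bromo-3,5-dimethoxyphenyl]-3-(3,6-diacetoxy-2-methoxyphenyl)propane-1,3-dione F2. Intramolecular Ullmann-type O-arylation of its diketonate (CuI, 1,10-phenanthroline, K3PO4, DMF, 90 °C) returns to the route at 14. An acetate lost in the basic coupling would be put back with Ac2O and pyridine, since the flavone has no other hydroxyl.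

**Step 10.** Acylation at the doubly ortho-substituted acyl chloride may be slow. That would give time for acylation of the enolate on oxygen or for transfer of the acetyl group from the C6' oxygen to the magnesium diketonate. The fallback replaces acylation under base by a Lewis-acid aldol reaction and an oxidation:
- 5 is converted with TMSOTf and Et3N into {[1-(2,4-bis(benzyloxy)-3,5-dimethoxyphenyl)ethenyl]oxy}trimethylsilane F3;
- 12 is reduced by Rosenmund reduction (H2, Pd/BaSO4, 2,6-lutidine) to 3,6-diacetoxy-2-methoxybenzaldehyde F4;
- Mukaiyama aldol addition (BF3·OEt2, CH2Cl2, −78 °C) joins them to racemic 1-[2,4-bis(benzyloxy)-3,5-dimethoxyphenyl]-3-(3,6-diacetoxy-2-methoxyphenyl)-3-hydroxypropan-1-one F5;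
- Dess–Martin oxidation of F5 returns to the route at 13.

**Step 3.** Reductive elimination of the aryl–oxygen bond at a carbon flanked by an acetyl group and a methoxyl may fail, leading to loss of bromine by reduction, or the hot hydroxide may cause condensation of the methyl ketone. The fallback forms a C–B bond first under weak base. From 3, Miyaura borylation (B2pin2, Pd(dppf)Cl2, KOAc, dioxane, 90 °C) gives 1-[4-(benzyloxy)-3,5-dimethoxy-2-(4,4,5,5-tetramethyl-1,3,2-dioxaborolan-2-yl)phenyl]ethanone F6. Oxidation with NaBO3 in THF/H2O returns to the route at 4.

**Step 2.** Bromination may take place at the methyl group through the enol instead of on the ring, because the ring positions are next to the deactivating acetyl group. The fallback masks the ketone so that no enol can form. From 2, ethylene glycol and TsOH (toluene, reflux, water removal) give 2-[4-(benzyloxy)-3,5-dimethoxyphenyl]-2-methyl-1,3-dioxolane F7. NBS in MeCN with NaHCO3 brominates the ring to 2-[4-(benzyloxy)-2-bromo-3,5-dimethoxyphenyl]-2-methyl-1,3-dioxolane F8. Aqueous HCl in THF returns to the route at 3.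

**Step 12.** The newly freed hydroquinone may be oxidised by traces of air in the basic medium, or methoxide may open the pyranone at C2. The fallback reverses the order of the last two steps and makes the final step acidic. From 14, hydrogenolysis (H2, Pd/C, EtOAc) gives 2-(3,6-diacetoxy-2-methoxyphenyl)-5,7-dihydroxy-6,8-dimethoxy-4H-chromen-4-one F9. Acid-catalysed methanolysis (HCl generated from AcCl in MeOH, rt) returns to the route at 16 without passing through 15.

## Further compounds

F1 | step 11 | 1-[2,4-bis(benzyloxy)-6-bromo-3,5-dimethoxyphenyl]ethanone | CC(=O)c1c(Br)c(OC)c(OCc2ccccc2)c(OC)c1OCc1ccccc1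
F2 | step 11 | 1-[2,4-bis(benzyloxy)-6-bromo-3,5-dimethoxyphenyl]-3-(3,6-diacetoxy-2-methoxyphenyl)propane-1,3-dione | COc1c(Br)c(C(=O)CC(=O)c2c(OC)c(OC(C)=O)ccc2OC(C)=O)c(OCc2ccccc2)c(OC)c1OCc1ccccc1
F3 | step 10 | {[1-(2,4-bis(benzyloxy)-3,5-dimethoxyphenyl)ethenyl]oxy}trimethylsilane | C=C(O[Si](C)(C)C)c1cc(OC)c(OCc2ccccc2)c(OC)c1OCc1ccccc1
F4 | step 10 | 3,6-diacetoxy-2-methoxybenzaldehyde | COc1c(OC(C)=O)ccc(OC(C)=O)c1C=O
F5 | step 10 | racemic 1-[2,4-bis(benzyloxy)-3,5-dimethoxyphenyl]-3-(3,6-diacetoxy-2-methoxyphenyl)-3-hydroxypropan-1-one | COc1cc(C(=O)CC(O)c2c(OC)c(OC(C)=O)ccc2OC(C)=O)c(OCc2ccccc2)c(OC)c1OCc1ccccc1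
F6 | step 3 | 1-[4-(benzyloxy)-3,5-dimethoxy-2-(4,4,5,5-tetramethyl-1,3,2-dioxaborolan-2-yl)phenyl]ethanone | CC(=O)c1cc(OC)c(OCc2ccccc2)c(OC)c1B1OC(C)(C)C(C)(C)O1
F7 | step 2 | 2-[4-(benzyloxy)-3,5-dimethoxyphenyl]-2-methyl-1,3-dioxolane | COc1cc(C2(C)OCCO2)cc(OC)c1OCc1ccccc1
F8 | step 2 | 2-[4-(benzyloxy)-2-bromo-3,5-dimethoxyphenyl]-2-methyl-1,3-dioxolane | COc1cc(C2(C)OCCO2)c(Br)c(OC)c1OCc1ccccc1
F9 | step 12 | 2-(3,6-diacetoxy-2-methoxyphenyl)-5,7-dihydroxy-6,8-dimethoxy-4H-chromen-4-one | COc1c(OC(C)=O)ccc(OC(C)=O)c1-c1cc(=O)c2c(O)c(OC)c(O)c(OC)c2o1
A1 | alternative 1 | 4-hydroxy-3,5-dimethoxy-6-{4-[2-methoxy-3,6-bis(methoxymethoxy)phenyl]-2-oxobut-3-yn-1-yl}-2H-pyran-2-one | O=C1OC(CC(=O)C#Cc2c(OC)c(OCOC)ccc2OCOC)=C(OC)C(O)=C1OC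
A2 | alternative 1 | 5,7-dihydroxy-6,8-dimethoxy-2-[2-methoxy-3,6-bis(methoxymethoxy)phenyl]-4H-chromen-4-one | COc1c(OCOC)ccc(OCOC)c1-c1cc(=O)c2c(O)c(OC)c(O)c(OC)c2o1
A3 | alternative 2 | 3,5-bis(benzyloxy)-2,4-dimethoxy-6-[(triphenylphosphoranylidene)acetyl]phenyl 3,6-bis(benzyloxy)-2-methoxybenzoate | COc1c(OCc2ccccc2)ccc(OCc2ccccc2)c1C(=O)Oc1c(OC)c(OCc2ccccc2)c(OC)c(OCc2ccccc2)c1C(=O)C=P(c1ccccc1)(c1ccccc1)c1ccccc1
A4 | alternative 2 | 5,7-bis(benzyloxy)-2-[3,6-bis(benzyloxy)-2-methoxyphenyl]-6,8-dimethoxy-4H-chromen-4-one | COc1c(OCc2ccccc2)ccc(OCc2ccccc2)c1-c1cc(=O)c2c(OCc3ccccc3)c(OC)c(OCc3ccccc3)c(OC)c2o1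
A5 | alternative 3 | 2-bromo-3-methoxy-4-(methoxymethoxy)phenyl 5,7-bis(benzyloxy)-6,8-dimethoxy-4-oxo-4H-chromene-3-carboxylate | COCOc1ccc(OC(=O)c2coc3c(OC)c(OCc4ccccc4)c(OC)c(OCc4ccccc4)c3c2=O)c(Br)c1OC
A6 | alternative 3 | lactone-bridged protected flavone: chromeno[4,3-b]chromene-6,7-dione in which the carboxyl on flavone C3 is esterified by the C6' oxygen, with benzyloxy groups at flavone C5 and C7, methoxy groups at C6, C8 and C2', and a methoxymethoxy group at C3' | O=C1Oc2ccc(OCOC)c(OC)c2-c2oc3c(OC)c(OCc4ccccc4)c(OC)c(OCc4ccccc4)c3c(=O)c21
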